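**Retrosynthetic overview**

- Numbering: ring C1 (C=O), C2=C3, C4 (CHOMe), C5 (CH2), C6 (quaternary, allyl); side chain C7 (CHMe), C8 (ArCHOH). The strategy rests on the ring ketone C1 standing next to quaternary C6, with the methoxy carbon C4 joined to C6 through C5. This is the pattern left by a Prins ring closure (C4–C5) that ends in a pinacol shift of C7 from C1 to C6.
- Disconnections, backwards: C2=C3 (Saegusa oxidation) ⇒ ketone 21; C4–C5 and C6–C7 (Prins–pinacol) ⇒ acyclic silyl ether 18; C1–C2 (organocerium addition) ⇒ dienone 13; C1–C6 (alkenyllithium on a Weinreb amide) ⇒ 10; C7–C8 (Evans syn aldol) ⇒ 4 + 5.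
- Stereocontrol: C7 and C8 from the auxiliary; C1 by Felkin addition, then copied onto C6 by the suprafacial shift; C4 by the chair of the ring closure.
- Ring order: one ring only, the cyclohexanone, closed in step 8.

Key step: step 8

Remark: vinylmagnesium bromide (THF solution) is taken as a commercial reagent; the labels C1–C8 are used for the same atoms in all open-chain intermediates.

**Route**

Step 1
Reactants: 1 2,3-dibromopropene; 2 vinylmagnesium bromide
Product: 3 2-bromopenta-1,4-diene
Conditions: CuI (5 mol%), THF, 0 °C → rt; distillation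
Reagents that add atoms: none
Why: Copper-catalysed allylic substitution of the allylic bromide by the vinyl Grignard reagent (SN2 and SN2′ give the same product), the vinylic C–Br bond being inert under these conditions.

Step 2
Reactants: 4 (R)-4-benzyl-3-propanoyloxazolidin-2-one; 5 3,4,5-trimethoxybenzaldehyde
Product: 8 (R)-4-benzyl-3-[(2R,3R)-3-hydroxy-2-methyl-3-(3,4,5-trimethoxyphenyl)propanoyl]oxazolidin-2-one, via dibutylboron Z-enolate 6 (not isolated), via dibutylboron aldolate 7 (not isolated)
Conditions: n-Bu2BOTf, Et3N, CH2Cl2, 0 °C; then 5, −78 → 0 °C; pH 7 buffer, MeOH, 30% H2O2, 0 °C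
Reagents that add atoms: none
Why: Evans syn aldol reaction, in which the Z-boron enolate reacts through a Zimmerman–Traxler chair on the enolate face away from the benzyl group of the dipole-minimised auxiliary and so should set C7 (R) and C8 (R) in the syn relationship.

Step 3
Reactants: 8 aldol adduct
Product: 9 (2R,3R)-3-hydroxy-N-methoxy-N,2-dimethyl-3-(3,4,5-trimethoxyphenyl)propanamide
Conditions: MeNHOMe·HCl, AlMe3, THF, −20 → 0 °C; aq. Rochelle salt
Reagents that add atoms: N,O-dimethylhydroxylamine hydrochloride, CNOC.Cl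
Why: Weinreb transamidation with the aluminium amide, where the aluminium alkoxide of the β-hydroxyl directs attack to the exocyclic carbonyl, so that the auxiliary is released intact and C7 is not epimerised.

Step 4
Reactants: 9 hydroxy Weinreb amide
Product: 10 (2R,3R)-3-(tert-butyldimethylsilyloxy)-N-methoxy-N,2-dimethyl-3-(3,4,5-trimethoxyphenyl)propanamide
Conditions: TBSOTf, 2,6-lutidine, CH2Cl2, −78 → 0 °C
Reagents that add atoms: tert-butyldimethylsilyl trifluoromethanesulfonate, CC(C)(C)[Si](C)(C)OS(=O)(=O)C(F)(F)F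
Why: Silyl triflate silylation of the hindered benzylic hydroxyl gives a non-chelating ether that survives the organometallic steps and the Lewis acid of step 8.

Step 5
Reactants: 3 2-bromopenta-1,4-diene; 10 silylated Weinreb amide
Product: 13 (6R,7R)-7-(tert-butyldimethylsilyloxy)-6-methyl-4-methylidene-7-(3,4,5-trimethoxyphenyl)hept-1-en-5-one, via penta-1,4-dien-2-yllithium 11 (not isolated), via lithium tetrahedral adduct 12 (not isolated)
Conditions: 3, t-BuLi (2 equiv per 3), Et2O, −78 °C; then 10, THF, −78 → −40 °C; inverse quench into cold 0.5 M HCl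
Reagents that add atoms: none
Why: Bromine–lithium exchange at −78 °C should outrun deprotonation of the doubly allylic CH2, and the Weinreb ketone synthesis stops at the chelated adduct, so that neither over-addition nor epimerisation at C7 is expected and the acidic inverse quench protonates the released amine before it can add to the methylene ketone.

Step 6
Reactants: 13 dienone; 14 3-bromo-1,1-dimethoxypropane
Product: 17 (1R,2R,3R)-1-(tert-butyldimethylsilyloxy)-6,6-dimethoxy-2-methyl-3-(penta-1,4-dien-2-yl)-1-(3,4,5-trimethoxyphenyl)hexan-3-ol, via Grignard reagent 15 (not isolated), via organocerium reagent 16 (not isolated)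
Conditions: 14, Mg, THF, rt; anhydrous CeCl3, THF, −78 °C; then 13, −78 °C; H2O, aq. NH4Cl
Reagents that add atoms: none
Why: Organocerium 1,2-addition to a hindered, enolisable enone avoids conjugate addition and deprotonation, and Felkin–Anh control from C7 (CH(OTBS)Ar branch anti to the nucleophile, attack past the C7 hydrogen on the alkenyl side, no chelate with the silyl ether) should set C1 as R, with the hydroxyl syn to the C7 methyl in the zigzag C2–C1–C7–C8.

Step 7
Reactants: 17 tertiary allylic alcohol
Product: 18 (1R,2R,3R)-1-(tert-butyldimethylsilyloxy)-6,6-dimethoxy-2-methyl-3-(penta-1,4-dien-2-yl)-1-(3,4,5-trimethoxyphenyl)-3-(trimethylsilyloxy)hexane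
Conditions: N-(trimethylsilyl)imidazole, CH2Cl2, rt → 40 °C
Reagents that add atoms: N-(trimethylsilyl)imidazole, C[Si](C)(C)n1ccnc1
Why: Neutral silyl transfer puts the small trimethylsilyl group on the hindered tertiary hydroxyl without touching the dimethyl acetal (a silyl triflate with a pyridine base would activate it), and this silyl group is the one that leaves oxygen most easily at the end of step 8.

Step 8
Reactants: 18 tertiary allylic trimethylsilyl ether with C4 dimethyl acetal
Product: 21 (2R,4S)-2-allyl-2-[(1R,2S)-1-(tert-butyldimethylsilyloxy)-1-(3,4,5-trimethoxyphenyl)propan-2-yl]-4-methoxycyclohexan-1-one (2,3-dihydromegaphone TBS ether), via oxocarbenium ion 19 (not isolated), via cyclohexyl cation 20 (not isolated)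
Conditions: TMSOTf (0.2 equiv), 2,6-di-tert-butyl-4-methylpyridine (0.3 equiv), CH2Cl2 (dilute), −78 → −40 °C; Et3N, aq. NaHCO3
Reagents that add atoms: none
Why: TMSOTf ionises the dimethyl acetal to the (E)-methoxy-oxocarbenium ion 19, the terminal alkene carbon C5 attacks C4 in a chair-like 6-endo-trig closure that leaves the tertiary cation 20 at C6, and the axial C1–C7 bond then shifts to C6 with retention at C7 while C1 becomes the ketone and gives its silyl group back as TMSOTf, so the promoter turns over. The closest known reaction type is the pinacol-terminated Prins cyclisation of acetal-tethered allylic silyl ethers (Prins–pinacol reaction), in which a substituent on the silyloxy carbon moves to the neighbouring ring cation. C6 takes its configuration from C1 because the shift is suprafacial. C4 is set by the chair that carries the oxocarbenium methoxy group equatorial and the C7 branch axial, which should be preferred because an equatorial branch would eclipse the allyl group on C6 (A(1,2) strain); this places OMe cis to C7. The step needs side-chain migration in preference to ring-bond migration, proton loss or capture of the cation by the arene: the axial C1–C7 bond is the one aligned with the empty orbital, a secondary carbon migrates better than the ring methylene, and the β-silyloxy group makes the shift fast. The hindered pyridine removes traces of triflic acid so that the benzylic and the tertiary allylic silyl ethers are not ionised.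

Step 9
Reactants: 21 2,3-dihydromegaphone TBS ether
Product: 22 (4S,6R)-6-allyl-6-[(1R,2S)-1-(tert-butyldimethylsilyloxy)-1-(3,4,5-trimethoxyphenyl)propan-2-yl]-4-methoxy-1-(trimethylsilyloxy)cyclohex-1-ene
Conditions: LDA, TMSCl, THF, −78 °C; cold aq. NaHCO3, pentane
Reagents that add atoms: chlorotrimethylsilane, C[Si](C)(C)Cl
Why: Kinetic enolate formation and O-silylation can take place only towards C2 because C6 is quaternary, so a single silyl enol ether should form with C4 and C6 untouched.

Step 10
Reactants: 22 silyl enol ether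
Product: 23 (4R,6R)-6-allyl-6-[(1R,2S)-1-(tert-butyldimethylsilyloxy)-1-(3,4,5-trimethoxyphenyl)propan-2-yl]-4-methoxycyclohex-2-en-1-one (megaphone TBS ether)
Conditions: Pd(OAc)2 (1.1 equiv), MeCN, rt
Reagents that add atoms: none
Why: Saegusa–Ito oxidation, in which the palladium(II) enolate formed with loss of trimethylsilyl acetate undergoes β-hydride elimination of a C3 hydrogen and so installs the C2=C3 double bond without base.

Step 11
Reactants: 23 megaphone TBS ether
Product: 24 megaphone, (4R,6R)-6-allyl-6-[(1R,2S)-1-hydroxy-1-(3,4,5-trimethoxyphenyl)propan-2-yl]-4-methoxycyclohex-2-en-1-one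
Conditions: TBAF, AcOH, THF, 0 °C → rt
Reagents that add atoms: none
Why: Fluoride cleaves the Si–O bond, and the acetic acid buffer keeps the medium from becoming basic enough to deprotonate the enone at C4 or disturb the γ-hydroxy ketone.

**Compound list**

1 | 2,3-dibromopropene | C=C(Br)CBr | starting material
2 | vinylmagnesium bromide | C=C[Mg]Br | starting material
3 | 2-bromopenta-1,4-diene | C=CCC(Br)=C | intermediate
4 | (R)-4-benzyl-3-propanoyloxazolidin-2-one | CCC(=O)N1[C@H](Cc2ccccc2)COC1=O | starting material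
5 | 3,4,5-trimethoxybenzaldehyde | COc1cc(C=O)cc(OC)c1OC | starting material
6 | dibutylboron Z-enolate of 4 | C/C=C(\OB(CCCC)CCCC)N1[C@H](Cc2ccccc2)COC1=O | intermediate
7 | dibutylboron aldolate of 8 | O=C1OC[C@@H](Cc2ccccc2)N1C(=O)[C@H](C)[C@@H](OB(CCCC)CCCC)c3cc(OC)c(OC)c(OC)c3 | intermediate
8 | (R)-4-benzyl-3-[(2R,3R)-3-hydroxy-2-methyl-3-(3,4,5-trimethoxyphenyl)propanoyl]oxazolidin-2-one | O=C1OC[C@@H](Cc2ccccc2)N1C(=O)[C@H](C)[C@@H](O)c3cc(OC)c(OC)c(OC)c3 | intermediate
9 | (2R,3R)-3-hydroxy-N-methoxy-N,2-dimethyl-3-(3,4,5-trimethoxyphenyl)propanamide | CON(C)C(=O)[C@H](C)[C@@H](O)c1cc(OC)c(OC)c(OC)c1 | intermediate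
10 | (2R,3R)-3-(tert-butyldimethylsilyloxy)-N-methoxy-N,2-dimethyl-3-(3,4,5-trimethoxyphenyl)propanamide | CON(C)C(=O)[C@H](C)[C@@H](O[Si](C)(C)C(C)(C)C)c1cc(OC)c(OC)c(OC)c1 | intermediate
11 | penta-1,4-dien-2-yllithium | [Li]C(=C)CC=C | intermediate
12 | lithium tetrahedral adduct of 11 and 10 (new carbon unassigned) | C=CCC(=C)C(O[Li])(N(C)OC)[C@H](C)[C@@H](O[Si](C)(C)C(C)(C)C)c1cc(OC)c(OC)c(OC)c1 | intermediate
13 | (6R,7R)-7-(tert-butyldimethylsilyloxy)-6-methyl-4-methylidene-7-(3,4,5-trimethoxyphenyl)hept-1-en-5-one | C=CCC(=C)C(=O)[C@H](C)[C@@H](O[Si](C)(C)C(C)(C)C)c1cc(OC)c(OC)c(OC)c1 | intermediate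
14 | 3-bromo-1,1-dimethoxypropane | COC(CCBr)OC | starting material
15 | (3,3-dimethoxypropyl)magnesium bromide | COC(CC[Mg]Br)OC | intermediate
16 | (3,3-dimethoxypropyl)cerium dichloride | COC(CC[Ce](Cl)Cl)OC | intermediate
17 | (1R,2R,3R)-1-(tert-butyldimethylsilyloxy)-6,6-dimethoxy-2-methyl-3-(penta-1,4-dien-2-yl)-1-(3,4,5-trimethoxyphenyl)hexan-3-ol | C=CCC(=C)[C@@](O)(CCC(OC)OC)[C@H](C)[C@@H](O[Si](C)(C)C(C)(C)C)c1cc(OC)c(OC)c(OC)c1 | intermediate
18 | trimethylsilyl ether of 17 (Prins–pinacol precursor) | C=CCC(=C)[C@@](O[Si](C)(C)C)(CCC(OC)OC)[C@H](C)[C@@H](O[Si](C)(C)C(C)(C)C)c1cc(OC)c(OC)c(OC)c1 | intermediate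
19 | (E)-methoxy-oxocarbenium triflate from 18 | C=CCC(=C)[C@@](O[Si](C)(C)C)(CC/C=[O+]/C)[C@H](C)[C@@H](O[Si](C)(C)C(C)(C)C)c1cc(OC)c(OC)c(OC)c1.[O-]S(=O)(=O)C(F)(F)F | intermediate
20 | C6 cyclohexyl cation triflate (C7 on C1 cis to the C4 methoxy group) | C=CC[C+]1C[C@@H](OC)CC[C@@]1(O[Si](C)(C)C)[C@H](C)[C@@H](O[Si](C)(C)C(C)(C)C)c2cc(OC)c(OC)c(OC)c2.[O-]S(=O)(=O)C(F)(F)F | intermediate
21 | (2R,4S)-2-allyl-2-[(1R,2S)-1-(tert-butyldimethylsilyloxy)-1-(3,4,5-trimethoxyphenyl)propan-2-yl]-4-methoxycyclohexan-1-one | C=CC[C@]1([C@H](C)[C@@H](O[Si](C)(C)C(C)(C)C)c2cc(OC)c(OC)c(OC)c2)C[C@@H](OC)CCC1=O | intermediate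
22 | (4S,6R)-6-allyl-6-[(1R,2S)-1-(tert-butyldimethylsilyloxy)-1-(3,4,5-trimethoxyphenyl)propan-2-yl]-4-methoxy-1-(trimethylsilyloxy)cyclohex-1-ene | C=CC[C@]1([C@H](C)[C@@H](O[Si](C)(C)C(C)(C)C)c2cc(OC)c(OC)c(OC)c2)C[C@@H](OC)CC=C1O[Si](C)(C)C | intermediate
23 | megaphone TBS ether | C=CC[C@]1([C@H](C)[C@@H](O[Si](C)(C)C(C)(C)C)c2cc(OC)c(OC)c(OC)c2)C[C@@H](OC)C=CC1=O | intermediate
24 | megaphone | C=CC[C@]1([C@H](C)[C@@H](O)c2cc(OC)c(OC)c(OC)c2)C[C@@H](OC)C=CC1=O | target

**Step count**

Total: 11 steps. Longest linear sequence: 10 steps (4 → 24, steps 2–11).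

**Steps most likely to fail**

Step 8. The two chair-like closures may not be well discriminated, so that the oxocarbenium carbon C4 is attacked on both faces and C4 control is lost. The fallback sets C4 by a chiral acetal template instead of the chair; it sets out from 14 (joining 13 as in step 6) and returns at 21. Bromo acetal 14 is transacetalised with (2S,4S)-pentane-2,4-diol (PPTS, toluene, removal of methanol) to (4S,6S)-2-(2-bromoethyl)-4,6-dimethyl-1,3-dioxane F1. Its Grignard reagent F2 is turned into the organocerium reagent F3, which adds to 13 as in step 6 to give tertiary alcohol F4, and silylation as in step 7 gives trimethylsilyl ether F5. TiCl4 (CH2Cl2, −78 °C) should open the dioxane at the oxygen next to the axial methyl group with backside attack of the alkene, so the face of C4 is fixed by the template; on that model the (S,S)-diol is the enantiomer that delivers the required C4 configuration. The pinacol shift follows as before and gives hydroxypentyl ether ketone F6. Dess–Martin oxidation gives oxopentyl ether ketone F7, β-elimination (K2CO3, MeOH) frees C4 alcohol F8, and methylation (Me3OBF4, Proton Sponge, CH2Cl2) leads to 21.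

Step 6. Facial selectivity at the ketone may be poor, because the Felkin preference from C7 can be opposed by the β-silyloxy group; conjugate addition to the dienone or its enolisation may also compete. The fallback reverses the order of the two additions and uses chelation control; it sets out from 9 and returns at 17. Hydroxy amide 9 is treated with an excess of Grignard reagent 15 (THF, 0 °C) to give β-hydroxy ketone F9. Penta-1,4-dien-2-ylmagnesium bromide F10 (from 3 and Mg, THF) then adds to the magnesium alkoxide chelate of F9 from the face opposite the C7 methyl group, which should give diol F11 with the same (R)-C1. Selective silylation of the secondary benzylic hydroxyl (TBSCl, imidazole, DMF) gives 17.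

Step 5. The alkenyllithium may be lost by proton transfer from the doubly allylic CH2, and the released N,O-dimethylhydroxylamine may add to the methylene ketone during the quench. The fallback replaces the organolithium by a Nozaki–Hiyama–Kishi coupling followed by oxidation; it sets out from 10 and returns at 13. DIBAL-H (THF, −78 °C) reduces 10 to aldehyde F12. CrCl2 with catalytic NiCl2 in DMF couples F12 with 3 to allylic alcohol F13 (both carbinol epimers are used). Dess–Martin periodinane oxidises F13 to 13.

**Further compounds**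

F1 | step 8 | (4S,6S)-2-(2-bromoethyl)-4,6-dimethyl-1,3-dioxane | BrCCC1O[C@@H](C)C[C@H](C)O1
F2 | step 8 | Grignard reagent of F1 | Br[Mg]CCC1O[C@@H](C)C[C@H](C)O1
F3 | step 8 | organocerium reagent from F2 | Cl[Ce](Cl)CCC1O[C@@H](C)C[C@H](C)O1
F4 | step 8 | tertiary alcohol with the chiral dioxane acetal | C=CCC(=C)[C@@](O)(CCC1O[C@@H](C)C[C@H](C)O1)[C@H](C)[C@@H](O[Si](C)(C)C(C)(C)C)c2cc(OC)c(OC)c(OC)c2
F5 | step 8 | trimethylsilyl ether of F4 | C=CCC(=C)[C@@](O[Si](C)(C)C)(CCC1O[C@@H](C)C[C@H](C)O1)[C@H](C)[C@@H](O[Si](C)(C)C(C)(C)C)c2cc(OC)c(OC)c(OC)c2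
F6 | step 8 | hydroxypentyl ether ketone | C=CC[C@]1([C@H](C)[C@@H](O[Si](C)(C)C(C)(C)C)c2cc(OC)c(OC)c(OC)c2)C[C@@H](O[C@@H](C)C[C@H](C)O)CCC1=O
F7 | step 8 | oxopentyl ether ketone | C=CC[C@]1([C@H](C)[C@@H](O[Si](C)(C)C(C)(C)C)c2cc(OC)c(OC)c(OC)c2)C[C@@H](O[C@@H](C)CC(C)=O)CCC1=O
F8 | step 8 | C4 alcohol | C=CC[C@]1([C@H](C)[C@@H](O[Si](C)(C)C(C)(C)C)c2cc(OC)c(OC)c(OC)c2)C[C@@H](O)CCC1=O
F9 | step 6 | β-hydroxy ketone, (1R,2R)-1-hydroxy-6,6-dimethoxy-2-methyl-1-(3,4,5-trimethoxyphenyl)hexan-3-one | COC(CCC(=O)[C@H](C)[C@@H](O)c1cc(OC)c(OC)c(OC)c1)OC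
F10 | step 6 | penta-1,4-dien-2-ylmagnesium bromide | C=CCC(=C)[Mg]Br
F11 | step 6 | diol | C=CCC(=C)[C@@](O)(CCC(OC)OC)[C@H](C)[C@@H](O)c1cc(OC)c(OC)c(OC)c1
F12 | step 5 | aldehyde, (2R,3R)-3-(tert-butyldimethylsilyloxy)-2-methyl-3-(3,4,5-trimethoxyphenyl)propanal | O=C[C@H](C)[C@@H](O[Si](C)(C)C(C)(C)C)c1cc(OC)c(OC)c(OC)c1
F13 | step 5 | allylic alcohol (carbinol epimers) | C=CCC(=C)C(O)[C@H](C)[C@@H](O[Si](C)(C)C(C)(C)C)c1cc(OC)c(OC)c(OC)c1
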